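**Assumptions (one line each)**
- (S)-(+)-Linalool (coriandrol) is taken as a commercial, enantiopure starting material.
- Locants in names and text use cembrane numbering of the target: ring C1–C14, lactone C=O = C16, exo-CH2 = C17. The target is 1S,3R,4S,7R,8S,12S,13R,14R, with a cis-fused lactone and a cis-2,5-disubstituted THF.

**Retrosynthetic overview**
1. Target ⇒ late C13 acetylation and C3 desilylation of a macrocyclic hydroxy-lactone.
2. The 14-membered ring and the cis α-methylene-γ-lactone are formed together, last, by intramolecular In-Barbier allylation (C1–C14) of a (Z)-2-(bromomethyl)enoate onto a C13-hydroxy C14-aldehyde.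
3. The bromomethyl-enoate arm ⇐ Morita–Baylis–Hillman on a C1 aldehyde ⇐ Brown allylation of the C3 aldehyde (ozonolysis of the linalool vinyl group).
4. C9–C10 ⇐ Cu-catalysed opening of a West C8–C9 epoxide by an East C10–C14 Grignard (Brown syn-crotylation of TBSOCH2CHO).
5. Ring order: THF first (from (S)-linalool by allylic oxidation, Sharpless epoxidation, 5-exo epoxide opening), then macrocycle and lactone in one step.

**Route**

Step 1
Reactants: 1, (S)-(+)-linalool
Product: 2, (2E,6S)-2,6-dimethylocta-2,7-diene-1,6-diol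
Conditions: SeO2 (cat.), t-BuOOH, CH2Cl2, rt; then NaBH4, MeOH, 0 °C
Reagents that add atoms: selenium dioxide, O=[Se]=O (O source, recycled by tert-butyl hydroperoxide, CC(C)(C)OO)
Why: Riley allylic oxidation (ene/[2,3]) hydroxylates the E-methyl of the trisubstituted alkene only; NaBH4 returns over-oxidised enal; the carbinol centre (future C4) is untouched.

Step 2
Reactants: 2
Product: 3, (2S)-2-[(2R,5S)-5-ethenyl-5-methyloxolan-2-yl]propane-1,2-diol (C4 S, C7 R, C8 S)
Conditions: Ti(Oi-Pr)4, L-(+)-DET, t-BuOOH, 4 Å MS, CH2Cl2, −20 °C; then CSA (cat.), 0 °C→rt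
Reagents that add atoms: tert-butyl hydroperoxide, CC(C)(C)OO
Why: Sharpless asymmetric epoxidation with L-(+)-DET gives the (7S,8S)-epoxy alcohol (the tertiary vinyl carbinol is inert); 5-exo attack of the C4 tertiary OH at C7 with inversion sets 7R, retains 8S and gives the cis-THF.

Step 3
Reactants: 3
Product: 4, (2R,5S)-5-ethenyl-5-methyl-2-[(2S)-2-methyloxiran-2-yl]oxolane
Conditions: TsCl, Et3N, Bu2SnO (cat.), CH2Cl2, 0 °C→rt; then K2CO3, MeOH, rt
Reagents that add atoms: none
Why: Selective primary tosylation then intramolecular Williamson closure by the tertiary alkoxide; the C8–O bond is not broken, so C8 stays S.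

Step 4
Reactants: 5, (tert-butyldimethylsilyloxy)acetaldehyde; 6, cis-2-butene
Product: 7, (2R,3S)-1-(tert-butyldimethylsilyloxy)-3-methylpent-4-en-2-ol (C13 R, C12 S)
Conditions: 6, n-BuLi, KOt-Bu, THF, −78→−45 °C; (+)-Ipc2BOMe (from (−)-α-pinene), −78 °C; BF3·OEt2; 5, −78 °C; then NaOH, H2O2
Reagents that add atoms: none beyond the numbered reactants (Ipc auxiliary not incorporated)
Why: Brown asymmetric crotylboration; the (Z)-crotylborane gives the syn Me/OH pair through a chair transition state and the lIpc ligands select the aldehyde face giving 13R,12S.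

Step 5
Reactants: 7
Product: 8, TES ether of 7: (2R,3S)-1-(TBSO)-2-(triethylsilyloxy)-3-methylpent-4-ene
Conditions: TESCl, imidazole, DMF, 0 °C→rt
Reagents that add atoms: chlorotriethylsilane, CC[Si](Cl)(CC)CC
Why: Standard silylation; TES is chosen so it can later be removed together with the primary TBS while the hindered C3-OTBS survives.

Step 6
Reactants: 8
Product: 9, (2R,3S)-5-bromo-1-(TBSO)-2-(TESO)-3-methylpentane
Conditions: Cp2Zr(H)Cl, THF, rt; then NBS, 0 °C
Reagents that add atoms: N-bromosuccinimide, BrN1C(=O)CCC1=O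
Why: Schwartz hydrozirconation places Zr at the terminal carbon and bromination gives the anti-Markovnikov primary bromide; silyl ethers and both stereocentres are unaffected.

Step 7
Reactants: 9; 4
Product: 10, C4–C14 acetate: TBSO-C14H2–(13R)-CH(OTES)–(12S)-CH(Me)–(CH2)3–(8S)-C(Me)(OAc)–[(7R)-THF-(4S)-C(Me)]–CH=CH2
Conditions: 9, Mg, THF (Grignard); CuI (10 mol %), 4, −30→0 °C; then Ac2O, DMAP, 0 °C→rt
Reagents that add atoms: acetic anhydride, CC(=O)OC(C)=O
Why: Cu-catalysed Grignard opening of the 2,2-disubstituted epoxide at its CH2 (C9) forms C9–C10 and unveils the C8 tertiary alkoxide, which is acetylated in the same pot; no stereocentre is touched.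

Step 8
Reactants: 10
Product: 11, C3 aldehyde (2-formyl-2-methyl-THF; otherwise as 10)
Conditions: O3, CH2Cl2, −78 °C; then PPh3
Reagents that add atoms: ozone, [O-][O+]=O
Why: Ozonolysis of the only alkene; the aldehyde is α-quaternary and cannot epimerise.

Step 9
Reactants: 11
Product: 12, (3R)-homoallylic alcohol: …(4S)-C(Me)(O)–(3R)-CH(OH)–CH2–CH=CH2
Conditions: allylMgBr, (+)-Ipc2BOMe (from (−)-α-pinene), Et2O, −78 °C; then 11, −78 °C; H2O2, pH 7 buffer
Reagents that add atoms: allylmagnesium bromide, C=CC[Mg]Br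
Why: Brown asymmetric allylboration; the lIpc reagent overrides the weak bias of the α-quaternary α-alkoxy aldehyde and delivers allyl to the face giving 3R; buffered work-up keeps the tertiary acetate.

Step 10
Reactants: 12
Product: 13, C3 O-TBS ether of 12
Conditions: TBSOTf, 2,6-lutidine, CH2Cl2, −78→0 °C
Reagents that add atoms: tert-butyldimethylsilyl triflate, CC(C)(C)[Si](C)(C)OS(=O)(=O)C(F)(F)F
Why: Silyl triflate protects the hindered secondary alcohol (the only free OH).

Step 11
Reactants: 13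
Product: 14, C1 aldehyde: …(3R)-CH(OTBS)–CH2–CHO
Conditions: O3, CH2Cl2, −78 °C; then PPh3
Reagents that add atoms: ozone, [O-][O+]=O
Why: Ozonolysis of the sole (terminal) alkene gives the β-silyloxy aldehyde.

Step 12
Reactants: 14; 15, methyl acrylate
Product: 16, MBH adduct: …(3R)-CH(OTBS)–CH2–CH(OH)–C(=CH2)CO2Me (C1 carbinol epimers, both used)
Conditions: DABCO, 15 (excess), MeOH (cat.), rt, 3–5 d
Reagents that add atoms: none beyond the numbered reactants
Why: Morita–Baylis–Hillman reaction installs C15–C17; the new carbinol centre is destroyed in the next step.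

Step 13
Reactants: 16
Product: 17, (Z)-allylic bromide: …(3R)-CH(OTBS)–CH2–CH=C(CO2Me)–CH2Br (C2 cis to CH2Br)
Conditions: NBS, Me2S, CH2Cl2, 0 °C→rt
Reagents that add atoms: N-bromosuccinimide, BrN1C(=O)CCC1=O
Why: Corey–Kim-type activation with SN2′ allylic transposition gives the thermodynamically preferred (Z)-2-(bromomethyl)enoate; silyl ethers and acetate survive.

Step 14
Reactants: 17
Product: 18, C13,C14-diol (C3-OTBS, C8-OAc and bromo-enoate retained)
Conditions: HF·pyridine, pyridine, THF, 0 °C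
Reagents that add atoms: none
Why: Buffered fluoride removes the secondary TES and primary TBS much faster than the neopentyl-type secondary TBS at C3.

Step 15
Reactants: 18
Product: 19, (13R)-13-hydroxy C14-aldehyde
Conditions: TEMPO (cat.), PhI(OAc)2, CH2Cl2, rt; used crude
Reagents that add atoms: none
Why: Oxoammonium (TEMPO/BAIB) oxidation is selective for the primary alcohol; mildly acidic conditions avoid C13 epimerisation and leave the allylic bromide intact.

Step 16
Reactants: 19
Product: 20, macrocyclic cis-α-methylene-γ-lactone, 13-OH, 8-OAc, 3-OTBS (1S,14R formed)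
Conditions: In powder, THF/H2O (1:1), slow addition to ~2 mM, rt; then PPTS (cat.), CH2Cl2, rt
Reagents that add atoms: none
Why: Intramolecular indium Barbier allylation forms C1–C14 by γ-attack (creating the exo-methylene). The (Z)-allylindium reacts through a closed chair transition state to give the 1,14-syn adduct (cis-lactone), and In(III) chelation between the free C13-OH and C14=O gives 13,14-syn. Acid then closes the γ-lactone with loss of MeOH.

Step 17
Reactants: 20
Product: 21, 8,13-diacetate 3-O-TBS ether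
Conditions: Ac2O, pyridine, DMAP (cat.), CH2Cl2, 0 °C→rt
Reagents that add atoms: acetic anhydride, CC(=O)OC(C)=O
Why: Acetylation of the only free (secondary) hydroxyl under mild conditions that do not isomerise the exo-methylene.

Step 18
Reactants: 21
Product: 22, target (CID 10479028)
Conditions: HF·pyridine, THF, rt (or 48% aq. HF, MeCN)
Reagents that add atoms: none
Why: Acidic fluoride desilylation frees C3-OH without touching acetates or the α-methylene lactone, and avoids base-mediated oxa-Michael or translactonisation.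

**Compound list**

1 | (S)-(+)-linalool | CC(C)=CCC[C@](C)(O)C=C | starting material
2 | (2E,6S)-2,6-dimethylocta-2,7-diene-1,6-diol | OC/C(C)=C/CC[C@](C)(O)C=C | intermediate
3 | (2S)-2-[(2R,5S)-5-ethenyl-5-methyloxolan-2-yl]propane-1,2-diol | OC[C@](C)(O)[C@H]1CC[C@](C)(O1)C=C | intermediate
4 | (2R,5S)-5-ethenyl-5-methyl-2-[(2S)-2-methyloxiran-2-yl]oxolane | C1O[C@]1(C)[C@H]2CC[C@](C)(O2)C=C | intermediate
5 | (tert-butyldimethylsilyloxy)acetaldehyde | CC(C)(C)[Si](C)(C)OCC=O | starting material
6 | cis-2-butene | C/C=C\C | starting material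
7 | (2R,3S)-1-(TBSO)-3-methylpent-4-en-2-ol | CC(C)(C)[Si](C)(C)OC[C@H](O)[C@@H](C)C=C | intermediate
8 | (2R,3S)-1-(TBSO)-2-(TESO)-3-methylpent-4-ene | CC(C)(C)[Si](C)(C)OC[C@H](O[Si](CC)(CC)CC)[C@@H](C)C=C | intermediate
9 | (2R,3S)-5-bromo-1-(TBSO)-2-(TESO)-3-methylpentane | CC(C)(C)[Si](C)(C)OC[C@H](O[Si](CC)(CC)CC)[C@@H](C)CCBr | intermediate
10 | C4–C14 acetate (4S,7R,8S,12S,13R), vinyl at C4 | CC(C)(C)[Si](C)(C)OC[C@H](O[Si](CC)(CC)CC)[C@@H](C)CCC[C@](C)(OC(C)=O)[C@H]1CC[C@](C)(O1)C=C | intermediate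
11 | C3 aldehyde | CC(C)(C)[Si](C)(C)OC[C@H](O[Si](CC)(CC)CC)[C@@H](C)CCC[C@](C)(OC(C)=O)[C@H]1CC[C@](C)(O1)C=O | intermediate
12 | (3R)-homoallylic alcohol | CC(C)(C)[Si](C)(C)OC[C@H](O[Si](CC)(CC)CC)[C@@H](C)CCC[C@](C)(OC(C)=O)[C@H]1CC[C@](C)(O1)[C@H](O)CC=C | intermediate
13 | C3-OTBS ether | CC(C)(C)[Si](C)(C)OC[C@H](O[Si](CC)(CC)CC)[C@@H](C)CCC[C@](C)(OC(C)=O)[C@H]1CC[C@](C)(O1)[C@H](O[Si](C)(C)C(C)(C)C)CC=C | intermediate
14 | C1 aldehyde | CC(C)(C)[Si](C)(C)OC[C@H](O[Si](CC)(CC)CC)[C@@H](C)CCC[C@](C)(OC(C)=O)[C@H]1CC[C@](C)(O1)[C@H](O[Si](C)(C)C(C)(C)C)CC=O | intermediate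
15 | methyl acrylate | C=CC(=O)OC | starting material
16 | MBH adduct (C1-OH epimers) | CC(C)(C)[Si](C)(C)OC[C@H](O[Si](CC)(CC)CC)[C@@H](C)CCC[C@](C)(OC(C)=O)[C@H]1CC[C@](C)(O1)[C@H](O[Si](C)(C)C(C)(C)C)CC(O)C(=C)C(=O)OC | intermediate
17 | (Z)-2-(bromomethyl)enoate | CC(C)(C)[Si](C)(C)OC[C@H](O[Si](CC)(CC)CC)[C@@H](C)CCC[C@](C)(OC(C)=O)[C@H]1CC[C@](C)(O1)[C@H](O[Si](C)(C)C(C)(C)C)C/C=C(/C(=O)OC)CBr | intermediate
18 | C13,C14-diol | OC[C@H](O)[C@@H](C)CCC[C@](C)(OC(C)=O)[C@H]1CC[C@](C)(O1)[C@H](O[Si](C)(C)C(C)(C)C)C/C=C(/C(=O)OC)CBr | intermediate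
19 | (13R)-hydroxy C14-aldehyde | O=C[C@H](O)[C@@H](C)CCC[C@](C)(OC(C)=O)[C@H]1CC[C@](C)(O1)[C@H](O[Si](C)(C)C(C)(C)C)C/C=C(/C(=O)OC)CBr | intermediate
20 | macrocyclic hydroxy-lactone (13-OH, 8-OAc, 3-OTBS) | C=C1C(=O)O[C@H]2[C@H](O)[C@@H](C)CCC[C@](C)(OC(C)=O)[C@H]3CC[C@](C)(O3)[C@H](O[Si](C)(C)C(C)(C)C)C[C@@H]12 | intermediate
21 | 8,13-diacetate 3-O-TBS ether | C=C1C(=O)O[C@H]2[C@H](OC(C)=O)[C@@H](C)CCC[C@](C)(OC(C)=O)[C@H]3CC[C@](C)(O3)[C@H](O[Si](C)(C)C(C)(C)C)C[C@@H]12 | intermediate
22 | CID 10479028 (1S,3R,4S,7R,8S,12S,13R,14R) | C=C1C(=O)O[C@H]2[C@H](OC(C)=O)[C@@H](C)CCC[C@](C)(OC(C)=O)[C@H]3CC[C@](C)(O3)[C@H](O)C[C@@H]12 | target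

**Totals**
- Total steps: 18
- Longest linear sequence: 15 (steps 1–3 then 7–18; the East branch, steps 4–6 then 7–18, is also 15)

**Three steps most likely to fail, with fallbacks**
1. Step 16 (indium macrocyclisation; yield at high dilution and facial control at C1/C14). Fallback: make the C1–C14 bond intermolecularly, where the syn,syn outcome with an α-hydroxy aldehyde has open-chain precedent. Use the bromo-enoate arm built on a West fragment from opening epoxide 4 with a vinyl cuprate, and a C11–C14 hydroxy-aldehyde derived from 7. Then close the ring by RCM at C10=C11 and reduce that alkene with the exo-methylene temporarily masked as a thiol Michael adduct.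
2. Step 15 (selective oxidation to a free α-hydroxy aldehyde; over-oxidation, dimerisation or C13 epimerisation). Fallback: carry C13-O as a PMB ether (start from PMBOCH2CHO, DDQ to the PMP acetal, reductive opening), oxidise the primary alcohol with Dess–Martin periodinane, and cyclise the corresponding 2-(stannylmethyl)enoate with MgBr2·OEt2 (chelation-controlled allylstannane addition) instead of the Barbier reaction.
3. Step 12 (MBH on a hindered β-silyloxy aldehyde; slow, possible β-elimination). Fallback: replace amine catalysis by stoichiometric vinylalumination: add the [α-(methoxycarbonyl)vinyl]aluminium reagent from methyl propiolate and DIBAL/HMPA to aldehyde 14 at low temperature to give the same adduct 16.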